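**Retrosynthetic overview**
1. Target 18 ⇐ hydrogenation of the C11=C12 alkene of 17; the D ring (C13–C16 bond and the C16 tertiary alcohol) comes from an intramolecular carbonyl-ene reaction of an α-diketone.
2. The C ring comes from a Diels–Alder reaction of butadiene with the α-acyl unsaturated spiro-δ-lactone 13, which sets C8 and C9.
3. The spirolactone is opened at its acyl C–O bond (ester formation at C20–O) and at C9–C10 (one-carbon insertion with DMF-DMA).
4. Pivotal step: a C–B to C–O oxidation followed by a transannular oxa-Michael addition closes the C3–O–C6 ether. The resulting 6-oxabicyclo[3.2.1]octanone fixes C3 and then steers C10, C9 and C8.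
5. Everything derives from 4,4-dimethylcyclohexadienone through one enantioselective borylmethyl conjugate addition with formaldehyde aldol trapping (sets C5). Ring order: A, ether bridge, δ-lactone, C, D.

Assumption: locants C1–C20 follow kaurane numbering of the target (C1 and C15 ketones, C3–O–C6 ether, C7 lactone carbonyl, C20 lactone CH2, C16 carbinol); the target is (3S,5S,8S,9S,10S,13R,16R), and 7 is taken to be a catalogue chemical.

**Route**

Step 1
Reactants: 1 4,4-dimethylcyclohex-2-en-1-one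
Product: 2 4,4-dimethylcyclohexa-2,5-dien-1-one
Conditions: DDQ (1.3 equiv), TsOH (cat.), 1,4-dioxane, 100 °C
Reagents that add atoms: none
Why: DDQ dehydrogenation of a 4,4-disubstituted cyclohexenone to the cross-conjugated dienone is a standard oxidation, and no stereocentre is formed.

Step 2
Reactants: 2 4,4-dimethylcyclohexa-2,5-dien-1-one; 3 bis[(pinacolato)boryl]methane; 4 formaldehyde
Product: 6 (5R,6S)-6-(hydroxymethyl)-4,4-dimethyl-5-[(pinacolboryl)methyl]cyclohex-2-en-1-one, via lithium enolate 5 (not isolated)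
Conditions: Cu(MeCN)4PF6 (5 mol %), Josiphos-type chiral bisphosphine (6 mol %, antipode chosen for 5R), LiOt-Bu (1.2 equiv), THF, 0 °C; then monomeric CH2O in THF, −78 °C; H2O quench
Reagents that add atoms: none
Why: Proposed new method: the chiral Cu(I) alkoxide transmetalates with the alkoxide "ate" complex of 3 to give L*Cu–CH2Bpin, which adds 1,4 to one of the two homotopic enone units of the non-enolisable dienone (catalyst control sets C5 as R), Li/Cu exchange turns the catalyst over, and the regiodefined enolate 5 undergoes aldol addition to CH2O anti to the new C5 substituent (this C6 centre is erased in step 5); the closest known reactions are the Cu-catalysed enantioselective conjugate addition of borylmethylcopper to alkylidene malonates and the Cu-catalysed dialkylzinc desymmetrisation of 4,4-disubstituted cyclohexadienones with aldol trapping.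

Step 3
Reactants: 6 (5R,6S)-6-(hydroxymethyl)-4,4-dimethyl-5-[(pinacolboryl)methyl]cyclohex-2-en-1-one; 7 methyl 4,4-dimethoxy-3-oxopentanoate
Product: 8 {(1S,6R)-5,5-dimethyl-2-oxo-6-[(pinacolboryl)methyl]cyclohex-3-en-1-yl}methyl 4,4-dimethoxy-3-oxopentanoate
Conditions: 7 (3 equiv), toluene, 105 °C, 4 Å MS (removal of MeOH)
Reagents that add atoms: none
Why: Thermal transesterification of a β-keto ester through its acylketene forms the C20–O acyl bond under neutral conditions, so the elimination-prone aldol and the C–B bond survive and no stereocentre is touched.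

Step 4
Reactants: 8 {(1S,6R)-5,5-dimethyl-2-oxo-6-[(pinacolboryl)methyl]cyclohex-3-en-1-yl}methyl 4,4-dimethoxy-3-oxopentanoate
Product: 10 [(1R,2S,5S)-8,8-dimethyl-3-oxo-6-oxabicyclo[3.2.1]octan-2-yl]methyl 4,4-dimethoxy-3-oxopentanoate, via hydroxy enone 9 (not isolated)
Conditions: 30% H2O2, aq. NaHCO3, THF, 0 to 23 °C; then CSA (10 mol %), CH2Cl2, 23 °C
Reagents that add atoms: hydrogen peroxide, OO
Why: Boronate oxidation (1,2-metallate shift, C–B to C–O) unmasks the C6 alcohol, which closes by 5-exo-trig oxa-Michael addition onto C3 of the enone; the one-atom tether forces the new C3–O bond cis to C5–C6 and so sets C3 (S) (C2 of the bicycle is epimerisable and is erased in step 5).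

Step 5
Reactants: 10 [(1R,2S,5S)-8,8-dimethyl-3-oxo-6-oxabicyclo[3.2.1]octan-2-yl]methyl 4,4-dimethoxy-3-oxopentanoate; 11 N,N-dimethylformamide dimethyl acetal
Product: 13 (1S,2S,5S)-5′-(2,2-dimethoxypropanoyl)-8,8-dimethyl-2′H-spiro[6-oxabicyclo[3.2.1]octane-2,3′-pyran]-3,6′-dione, via enaminone 12 (not isolated)
Conditions: 11 (1.5 equiv), CH2Cl2, 0 to 23 °C; then TFA (3 equiv), 0 to 23 °C; crude 13 used directly
Reagents that add atoms: none
Why: Condensation of the active methylene with DMF-DMA gives enaminone 12, and under acid the more substituted ketone enol (C1=C10) attacks the vinylogous iminium carbon through a six-membered Mannich-type transition state and loses Me2NH (a Knoevenagel-type spiroannulation, the intramolecular counterpart of ketone/aminomethylene-1,3-dicarbonyl condensations); C9 bonds to the enol face on the side of the O–CH2 bridge, anti to the gem-dimethyl bridge (camphor-like bias), which sets quaternary C10 (S).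

Step 6
Reactants: 13 (1S,2S,5S)-5′-(2,2-dimethoxypropanoyl)-8,8-dimethyl-2′H-spiro[6-oxabicyclo[3.2.1]octane-2,3′-pyran]-3,6′-dione; 14 buta-1,3-diene
Product: 15 (3S,5S,8S,9S,10S)-3,6-epoxy-16,16-dimethoxy-1,15-dioxo-6,7:13,16-disecokaur-12-en-7,20-olide (cis-fused cyclohexene adduct)
Conditions: 14 (10 equiv), ZnCl2 (0.5 equiv), Et2O/CH2Cl2, 23 °C, sealed tube
Reagents that add atoms: none
Why: Diels–Alder reaction of a doubly activated 3-acyl-5,6-dihydropyran-2-one (ZnCl2 chelated between the two carbonyls); the diene adds to the lactone face flanked by the planar C1 ketone, anti to the bulky C5 bridgehead, giving the cis-fused adduct with C8 and C9 set (both S).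

Step 7
Reactants: 15 (3S,5S,8S,9S,10S)-3,6-epoxy-16,16-dimethoxy-1,15-dioxo-6,7:13,16-disecokaur-12-en-7,20-olide
Product: 17 (3S,5S,8S,9S,10S,13S,16R)-3,6-epoxy-16-hydroxy-1,15-dioxo-6,7-secokaur-11-en-7,20-olide, via diketone 16 (not isolated)
Conditions: TFA/H2O (9:1), 0 to 23 °C; concentrate; then Sc(OTf)3 (10 mol %), CH2Cl2, 23 °C
Reagents that add atoms: water, O
Why: Hydrolysis frees the α-diketone, whose activated C16 ketone undergoes an intramolecular carbonyl-ene reaction when the C8 acyl arm is axial: C16 bonds to C13 (five-membered ring, bicyclo[3.2.1]) while the pseudoaxial C11–H on the same face goes to oxygen, so the OH points to the C11/C12 bridge and C16 (R) and C13 are fixed.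

Step 8
Reactants: 17 (3S,5S,8S,9S,10S,13S,16R)-3,6-epoxy-16-hydroxy-1,15-dioxo-6,7-secokaur-11-en-7,20-olide
Product: 18 (3S,5S,8S,9S,10S,13R,16R)-3,6-epoxy-16-hydroxy-1,15-dioxo-6,7-secokauran-7,20-olide (target CNP0538153.1)
Conditions: H2 (1 atm), 10% Pd/C, EtOAc, 23 °C
Reagents that add atoms: none
Why: Heterogeneous hydrogenation of the isolated cis-disubstituted alkene leaves ketones, lactone and the tertiary α-ketol untouched and changes no stereocentre (the C13 descriptor changes from S to R by CIP priority only).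

**Compound list**
1 | 4,4-dimethylcyclohex-2-en-1-one | CC1(C)CCC(=O)C=C1 | starting material
2 | 4,4-dimethylcyclohexa-2,5-dien-1-one | CC1(C)C=CC(=O)C=C1 | intermediate
3 | bis[(pinacolato)boryl]methane | CC1(C)OB(CB2OC(C)(C)C(C)(C)O2)OC1(C)C | starting material
4 | formaldehyde | C=O | starting material
5 | lithium (3R)-4,4-dimethyl-3-[(pinacolboryl)methyl]cyclohexa-1,5-dien-1-olate | [Li+].CC1(C)C=CC([O-])=C[C@H]1CB2OC(C)(C)C(C)(C)O2 | intermediate
6 | (5R,6S)-6-(hydroxymethyl)-4,4-dimethyl-5-[(4,4,5,5-tetramethyl-1,3,2-dioxaborolan-2-yl)methyl]cyclohex-2-en-1-one | CC1(C)C=CC(=O)[C@H](CO)[C@H]1CB2OC(C)(C)C(C)(C)O2 | intermediate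
7 | methyl 4,4-dimethoxy-3-oxopentanoate | COC(=O)CC(=O)C(C)(OC)OC | starting material
8 | {(1S,6R)-5,5-dimethyl-2-oxo-6-[(pinacolboryl)methyl]cyclohex-3-en-1-yl}methyl 4,4-dimethoxy-3-oxopentanoate | CC1(C)C=CC(=O)[C@H](COC(=O)CC(=O)C(C)(OC)OC)[C@H]1CB2OC(C)(C)C(C)(C)O2 | intermediate
9 | [(1S,6R)-6-(hydroxymethyl)-5,5-dimethyl-2-oxocyclohex-3-en-1-yl]methyl 4,4-dimethoxy-3-oxopentanoate | CC1(C)C=CC(=O)[C@H](COC(=O)CC(=O)C(C)(OC)OC)[C@H]1CO | intermediate
10 | [(1R,2S,5S)-8,8-dimethyl-3-oxo-6-oxabicyclo[3.2.1]octan-2-yl]methyl 4,4-dimethoxy-3-oxopentanoate | CC1(C)[C@@H]2CC(=O)[C@H](COC(=O)CC(=O)C(C)(OC)OC)[C@H]1CO2 | intermediate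
11 | N,N-dimethylformamide dimethyl acetal | COC(OC)N(C)C | starting material
12 | [(1R,2S,5S)-8,8-dimethyl-3-oxo-6-oxabicyclo[3.2.1]octan-2-yl]methyl 2-[(dimethylamino)methylidene]-4,4-dimethoxy-3-oxopentanoate (E/Z mixture) | CC1(C)[C@@H]2CC(=O)[C@H](COC(=O)C(=CN(C)C)C(=O)C(C)(OC)OC)[C@H]1CO2 | intermediate
13 | (1S,2S,5S)-5′-(2,2-dimethoxypropanoyl)-8,8-dimethyl-2′H-spiro[6-oxabicyclo[3.2.1]octane-2,3′-pyran]-3,6′-dione | CC1(C)[C@@H]2CC(=O)[C@]3(COC(=O)C(C(=O)C(C)(OC)OC)=C3)[C@H]1CO2 | intermediate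
14 | buta-1,3-diene | C=CC=C | starting material
15 | (3S,5S,8S,9S,10S)-3,6-epoxy-16,16-dimethoxy-1,15-dioxo-6,7:13,16-disecokaur-12-en-7,20-olide | CC1(C)[C@@H]2CC(=O)[C@]3(COC(=O)[C@]4(CC=CC[C@H]43)C(=O)C(C)(OC)OC)[C@H]1CO2 | intermediate
16 | (3S,5S,8S,9S,10S)-3,6-epoxy-1,15,16-trioxo-6,7:13,16-disecokaur-12-en-7,20-olide | CC1(C)[C@@H]2CC(=O)[C@]3(COC(=O)[C@]4(CC=CC[C@H]43)C(=O)C(C)=O)[C@H]1CO2 | intermediate
17 | (3S,5S,8S,9S,10S,13S,16R)-3,6-epoxy-16-hydroxy-1,15-dioxo-6,7-secokaur-11-en-7,20-olide | CC1(C)[C@@H]2CC(=O)[C@]3(COC(=O)[C@@]45C[C@@H](C=C[C@H]43)[C@@](C)(O)C5=O)[C@H]1CO2 | intermediate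
18 | (3S,5S,8S,9S,10S,13R,16R)-3,6-epoxy-16-hydroxy-1,15-dioxo-6,7-secokauran-7,20-olide | CC1(C)[C@@H]2CC(=O)[C@]3(COC(=O)[C@@]45C[C@@H](CC[C@H]43)[C@@](C)(O)C5=O)[C@H]1CO2 | target

**Step count and risks**
Total steps: 8. Longest linear sequence: 8 (1 to 18); all other partners (3, 4, 7, 11, 14) are purchased.

Step 2 (the proposed new method) may fail on reactivity at the neopentyl β-carbon or on enantioselectivity. The fallback uses known chemistry, sets out from 2 and comes back at 10. Rh(I)/(S)-BINAP-catalysed 1,4-addition of potassium vinyltrifluoroborate (Hayashi–Miyaura) desymmetrises 2 to (S)-4,4-dimethyl-5-vinylcyclohex-2-en-1-one F1. LDA and then CH2O give the trans aldol (5R,6S)-6-(hydroxymethyl)-4,4-dimethyl-5-vinylcyclohex-2-en-1-one F2. Heating with 7 gives the β-keto ester [(1S,6R)-5,5-dimethyl-2-oxo-6-vinylcyclohex-3-en-1-yl]methyl 4,4-dimethoxy-3-oxopentanoate F3. OsO4/NaIO4 (Lemieux–Johnson) cleaves only the vinyl group to the aldehyde [(1S,6R)-6-formyl-5,5-dimethyl-2-oxocyclohex-3-en-1-yl]methyl 4,4-dimethoxy-3-oxopentanoate F4, which is reduced at once with NaBH(OAc)3 to 9 and closed with CSA to 10.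

Step 5 may fail through β-elimination of the acyloxy group or through a sluggish enol attack. The fallback uses known chemistry, sets out from 10 and comes back at 13. Paraformaldehyde with piperidinium acetate effects Knoevenagel condensation at the active methylene and in situ intramolecular Michael addition of the C10 enol (same facial bias), giving the saturated spirolactone (1S,2S,5S)-5′-(2,2-dimethoxypropanoyl)-8,8-dimethyltetrahydrospiro[6-oxabicyclo[3.2.1]octane-2,3′-pyran]-3,6′-dione F5. PhSeCl/pyridine gives the α-phenylselanyl β-keto lactone F6, and H2O2 (selenoxide syn-elimination) delivers 13.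

Step 7 may fail on ene regiochemistry (bicyclo[2.2.2] instead of [3.2.1]) or through ionic side reactions. The fallback replaces the pericyclic step by an aldol, sets out from 13 and comes back at 18. Diels–Alder reaction of 13 with 2-(trimethylsilyloxy)buta-1,3-diene gives the silyl enol ether adduct (12-trimethylsilyloxy analogue of 15) F7, with the silyloxy group on C12, "para" to C8. Aqueous TFA unmasks the 12-oxo triketone F8. Pyrrolidinium acetate promotes the reversible intramolecular aldol of the C13 enol onto the C16 ketone, giving the 12-oxo derivative of 18 F9 with the OH hydrogen-bonded to C12=O. TsNHNH2 condenses selectively with the least hindered C12 ketone to the tosylhydrazone F10, and catecholborane/NaOAc reduction gives 18.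

Further compounds
F1 | step 2 | (S)-4,4-dimethyl-5-vinylcyclohex-2-en-1-one | CC1(C)C=CC(=O)C[C@H]1C=C
F2 | step 2 | (5R,6S)-6-(hydroxymethyl)-4,4-dimethyl-5-vinylcyclohex-2-en-1-one | CC1(C)C=CC(=O)[C@H](CO)[C@H]1C=C
F3 | step 2 | [(1S,6R)-5,5-dimethyl-2-oxo-6-vinylcyclohex-3-en-1-yl]methyl 4,4-dimethoxy-3-oxopentanoate | CC1(C)C=CC(=O)[C@H](COC(=O)CC(=O)C(C)(OC)OC)[C@H]1C=C
F4 | step 2 | [(1S,6R)-6-formyl-5,5-dimethyl-2-oxocyclohex-3-en-1-yl]methyl 4,4-dimethoxy-3-oxopentanoate | CC1(C)C=CC(=O)[C@H](COC(=O)CC(=O)C(C)(OC)OC)[C@H]1C=O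
F5 | step 5 | (1S,2S,5S)-5′-(2,2-dimethoxypropanoyl)-8,8-dimethyltetrahydrospiro[6-oxabicyclo[3.2.1]octane-2,3′-pyran]-3,6′-dione (C5′ epimers) | CC1(C)[C@@H]2CC(=O)[C@]3(COC(=O)C(C(=O)C(C)(OC)OC)C3)[C@H]1CO2
F6 | step 5 | 5′-phenylselanyl derivative of F5 | CC1(C)[C@@H]2CC(=O)[C@]3(COC(=O)C([Se]c4ccccc4)(C(=O)C(C)(OC)OC)C3)[C@H]1CO2
F7 | step 7 | (3S,5S,8S,9S,10S)-3,6-epoxy-16,16-dimethoxy-1,15-dioxo-12-(trimethylsilyloxy)-6,7:13,16-disecokaur-12-en-7,20-olide | CC1(C)[C@@H]2CC(=O)[C@]3(COC(=O)[C@]4(CC=C(O[Si](C)(C)C)C[C@H]43)C(=O)C(C)(OC)OC)[C@H]1CO2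
F8 | step 7 | (3S,5S,8S,9S,10S)-3,6-epoxy-1,12,15,16-tetraoxo-6,7:13,16-disecokauran-7,20-olide | CC1(C)[C@@H]2CC(=O)[C@]3(COC(=O)[C@]4(CCC(=O)C[C@H]43)C(=O)C(C)=O)[C@H]1CO2
F9 | step 7 | 12-oxo derivative of 18 (3,6-epoxy-16-hydroxy-1,12,15-trioxo-6,7-secokauran-7,20-olide) | CC1(C)[C@@H]2CC(=O)[C@]3(COC(=O)[C@@]45C[C@@H](C(=O)C[C@H]43)[C@@](C)(O)C5=O)[C@H]1CO2
F10 | step 7 | C12 tosylhydrazone of F9 | CC1(C)[C@@H]2CC(=O)[C@]3(COC(=O)[C@@]45C[C@@H](C(=NNS(=O)(=O)c6ccc(C)cc6)C[C@H]43)[C@@](C)(O)C5=O)[C@H]1CO2
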